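Both pyran rings are opened at their ether oxygens, which leaves an open chain of three adjacent CH carbons: Ca (on C3 of quinolone A, bearing 2-methylprop-1-enyl), Cb (the fusion carbon of pyrans 1 and 2, bonded to CMe2) and Cc (the O–CH on C3 of quinolone B). Each bears one sp2 carbon and Cc an oxygen, so each can come from dichloromethane by boronic ester homologation. The key step inserts the third carbon into the Cb–B bond and lets magnesiated quinolone B displace chloride, making Cb–Cc and Cc–C3 and fixing Cc, with boron as latent pyran oxygen. Its precursor is the (+)-pinanediol Cb-boronate carrying Ca, the 4-methoxyquinolone and an isopropenyl group.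

Key step: step 10

Remarks on the chemistry
- Labels: pyran 1 = O, C4(A), C3(A), Ca, Cb, Cc; pyran 2 = O, C4(B), C3(B), Cc, Cb, CMe2. The two pyrans share the Cb–Cc bond and are cis-fused. Target configuration: Ca S, Cb S, Cc R.
- ArA = 4,7,8-trimethoxy-1-methyl-2-oxo-1,2-dihydroquinolin-3-yl; ArB = 7,8-dimethoxy-4-(methoxymethoxy)-1-methyl-2-oxo-1,2-dihydroquinolin-3-yl.
- Assumption: (+)-pinanediol is (1S,2S,3R,5S)-pinane-2,3-diol. With this diol each chloromethylene insertion gives the S chloride and each displacement inverts. Followed centre by centre, this leads to the configuration of the target at Ca, Cb and Cc with one diol throughout; no structure needed correction. Where a descriptor at Ca or Cb changes along the route, only the substituent priorities change, not the spatial arrangement.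
- Dichloromethane 13 supplies Ca, Cb and Cc. Its lithium carbenoid 14 cannot be stored, so step 7 is run afresh directly before each of steps 8, 9 and 10 and the cold solution is used at once.
- Order of the endgame: pyran 2 is closed by acid while Cc still carries boron, and pyran 1 is closed last under base, so that no acid meets an ionisable Cc–O bond.

Step 1
Reactants: 1 2,3-dimethoxyaniline
Product: 3 2,3-dimethoxy-N-methylaniline, via N-(methoxymethyl)-2,3-dimethoxyaniline 2 (not isolated)
Conditions: (CH2O)n, NaOMe, MeOH, 40 °C; then NaBH4, reflux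
Reagents that add atoms: formaldehyde (as paraformaldehyde), C=O
Why: Reductive amination in its methoxide variant: the aniline and formaldehyde give the N-methoxymethyl adduct, NaBH4 reduces it to N-methyl, and the secondary aniline does not condense again under these basic conditions, so monomethylation is expected.

Step 2
Reactants: 3 2,3-dimethoxy-N-methylaniline; 4 diethyl malonate
Product: 6 4-hydroxy-7,8-dimethoxy-1-methylquinolin-2(1H)-one, via ethyl N-(2,3-dimethoxyphenyl)-N-methylmalonamate 5 (not isolated)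
Conditions: Ph2O, 160 → 250 °C, EtOH distilled off
Reagents that add atoms: none
Why: Classical thermal malonate synthesis of 4-hydroxy-2-quinolones: N-acylation to 5 is followed by intramolecular C-acylation at the only free ortho carbon, which is para to a methoxy group, so the 7,8-dimethoxy pattern follows.

Step 3
Reactants: 6 4-hydroxy-7,8-dimethoxy-1-methylquinolin-2(1H)-one
Product: 7 4-hydroxy-3-iodo-7,8-dimethoxy-1-methylquinolin-2(1H)-one
Conditions: NIS, DMF, 0 °C → rt
Reagents that add atoms: N-iodosuccinimide, O=C1CCC(=O)N1I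
Why: Electrophilic iodination at C3, the enol carbon of the vinylogous acid, which is far more nucleophilic than the dimethoxybenzo ring.

Step 4
Reactants: 7 4-hydroxy-3-iodo-7,8-dimethoxy-1-methylquinolin-2(1H)-one
Product: 8 3-iodo-4,7,8-trimethoxy-1-methylquinolin-2(1H)-one
Conditions: Me2SO4, K2CO3, acetone, reflux
Reagents that add atoms: dimethyl sulfate, COS(=O)(=O)OC
Why: O-alkylation (Williamson type) of the vinylogous acid with a hard methylating agent; C3 is blocked by iodine and the N-methyl lactam keeps the 2-quinolone form.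

Step 5
Reactants: 7 4-hydroxy-3-iodo-7,8-dimethoxy-1-methylquinolin-2(1H)-one
Product: 9 3-iodo-7,8-dimethoxy-4-(methoxymethoxy)-1-methylquinolin-2(1H)-one
Conditions: MOMCl, iPr2NEt, CH2Cl2, 0 °C → rt
Reagents that add atoms: chloromethyl methyl ether, COCCl
Why: Acetal protection of the acidic 4-OH by O-alkylation; the MOM ether should withstand organolithium and organomagnesium reagents and fall later to acid.

Step 6
Reactants: 10 2-methylprop-1-enylboronic acid; 11 (+)-pinanediol
Product: 12 (+)-pinanediol (2-methylprop-1-en-1-yl)boronate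
Conditions: MgSO4, Et2O, rt
Reagents that add atoms: none
Why: Esterification of a boronic acid with a cis-1,2-diol, driven by the stability of the dioxaborolane and by removal of water.

Step 7
Reactants: 13 dichloromethane
Product: 14 dichloromethyllithium
Conditions: n-BuLi, THF, −100 °C; the cold solution is used at once
Reagents that add atoms: n-butyllithium, [Li]CCCC
Why: Deprotonation (lithium–hydrogen exchange) of dichloromethane by n-BuLi gives the carbenoid, which persists at −100 °C long enough to be trapped by a boronic ester, which is why a fresh batch is made directly before each of steps 8, 9 and 10.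

Step 8
Reactants: 12 (+)-pinanediol (2-methylprop-1-en-1-yl)boronate; 14 dichloromethyllithium; 8 3-iodo-4,7,8-trimethoxy-1-methylquinolin-2(1H)-one
Product: 17 (+)-pinanediol [(1R)-1-ArA-3-methylbut-2-en-1-yl]boronate, via allylic α-chloro boronic ester 15 (not isolated), via arylmagnesium chloride 16 (not isolated)
Conditions: 12 added to 14, THF, −100 °C; ZnCl2, −100 → −20 °C; then 16 (2 equiv; from 8, iPrMgCl·LiCl, THF, −40 °C), −78 °C → rt
Reagents that add atoms: none
Why: Matteson homologation followed by Grignard substitution: in the dichloromethyl borate the alkenyl group shifts from boron to carbon and the pinanediol decides which chloride leaves (S chloride 15, kept cold with ZnCl2 so that the allylic chloride does not epimerise), then the aryl group of the second borate shifts with inversion, which sets Ca (R) by diol control plus stereospecific displacement.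

Step 9
Reactants: 17 (+)-pinanediol [(1R)-1-ArA-3-methylbut-2-en-1-yl]boronate; 14 dichloromethyllithium
Product: 19 (+)-pinanediol [(3R,4R)-4-ArA-2,6-dimethylhepta-1,5-dien-3-yl]boronate, via α-chloro boronic ester 18 (not isolated)
Conditions: 17 added to 14, THF, −100 °C; ZnCl2, −100 °C → rt; then CH2=C(CH3)MgBr, −78 °C → rt
Reagents that add atoms: isopropenylmagnesium bromide, CC(=C)[Mg]Br
Why: Second Matteson cycle: Ca shifts to the new carbon with retention under pinanediol control (S chloride 18) and the isopropenyl group then shifts from boron with inversion, which sets Cb (R) without reference to Ca, while the methoxyquinolone is inert to the carbenoid and to the alkenyl Grignard reagent at these temperatures.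

Step 10
Reactants: 19 (+)-pinanediol [(3R,4R)-4-ArA-2,6-dimethylhepta-1,5-dien-3-yl]boronate; 14 dichloromethyllithium; 9 3-iodo-7,8-dimethoxy-4-(methoxymethoxy)-1-methylquinolin-2(1H)-one
Product: 22 (+)-pinanediol [(1R,2R,3S)-3-ArA-1-ArB-5-methyl-2-(prop-1-en-2-yl)hex-4-en-1-yl]boronate, via α-chloro boronic ester 20 (not isolated), via arylmagnesium chloride 21 (not isolated)
Conditions: 19 added to 14, THF, −100 °C; ZnCl2, −100 °C → rt; then 21 (3 equiv; from 9, iPrMgCl·LiCl, THF, −40 °C), −78 °C → rt
Reagents that add atoms: none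
Why: Carbenoid 14 adds to the boron of 19, and on warming with ZnCl2 the Cb–B bond shifts to the carbenoid carbon with retention at Cb and loss of one chloride (bond Cb–Cc, chloride 20); Grignard 21 then adds to boron and its C3 carbon shifts anti to the C–Cl bond, with inversion at Cc (bond Cc–C3 of quinolone B). The closest known reaction is the Matteson chain extension of pinanediol boronic esters with Grignard substitution of the α-chloride, iterated over contiguous centres and also run on allylic boronic esters and with aryl Grignard reagents. No ring is closed. The new centre Cc is set by the diol, which selects the chloride that leaves from the borate (S chloride), and by the stereospecific inversion, so Cc becomes R whatever Ca and Cb are. The step needs attack at boron rather than at the quinolone carbonyl groups or the allylic Cb–H, and 1,2-shift rather than loss of HCl; the strong Lewis acidity of boron towards both carbanions, the low basicity of the chelated aryl Grignard reagent and the intramolecular anti-periplanar shift secure this, and ZnCl2 binds free chloride so that 20 does not epimerise.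

Step 11
Reactants: 22 (+)-pinanediol [(1R,2R,3S)-3-ArA-1-ArB-5-methyl-2-(prop-1-en-2-yl)hex-4-en-1-yl]boronate
Product: 24 (+)-pinanediol {(3R,4R)-3-[(1S)-1-ArA-3-methylbut-2-en-1-yl]-7,8-dimethoxy-2,2,6-trimethyl-5-oxo-3,4,5,6-tetrahydro-2H-pyrano[3,2-c]quinolin-4-yl}boronate, via free 4-hydroxyquinolone 23 (not isolated)
Conditions: TsOH·H2O, CH2Cl2, 0 °C → rt
Reagents that add atoms: none
Why: The acid first hydrolyses the MOM acetal and then protonates the 1,1-disubstituted alkene, whose tertiary cation is captured by the 4-OH of quinolone B in a Markovnikov hydroalkoxylation (the closure that turns cannabidiol-type isopropenyl phenols into dimethylchromans and 3-prenyl-4-hydroxy-2-quinolones into dihydropyranoquinolones), reversibly, so the more stable 2-quinolone ether is expected; no stereocentre is formed and the C–B bond at Cc cannot ionise as a C–O bond would.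

Step 12
Reactants: 24 (+)-pinanediol {(3R,4R)-3-[(1S)-1-ArA-3-methylbut-2-en-1-yl]-7,8-dimethoxy-2,2,6-trimethyl-5-oxo-3,4,5,6-tetrahydro-2H-pyrano[3,2-c]quinolin-4-yl}boronate
Product: 25 (3S,4R)-3-[(1S)-1-ArA-3-methylbut-2-en-1-yl]-4-hydroxy-7,8-dimethoxy-2,2,6-trimethyl-3,4-dihydro-2H-pyrano[3,2-c]quinolin-5(6H)-one
Conditions: 30% H2O2, NaOH, THF/H2O, 0 °C → rt
Reagents that add atoms: hydrogen peroxide, OO
Why: Hydroperoxide adds to boron and Cc shifts from boron to oxygen with retention (standard oxidation of boronic esters), so the carbinol keeps the geometry at Cc (R), while the remaining trisubstituted alkene and both quinolones are inert to alkaline H2O2.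

Step 13
Reactants: 25 (3S,4R)-3-[(1S)-1-ArA-3-methylbut-2-en-1-yl]-4-hydroxy-7,8-dimethoxy-2,2,6-trimethyl-3,4-dihydro-2H-pyrano[3,2-c]quinolin-5(6H)-one
Product: 26 target CNP0314650.1 (Ca S; Cb S; Cc R)
Conditions: KN(SiMe3)2, 18-crown-6, THF, 0 → 60 °C
Reagents that add atoms: none
Why: Intramolecular nucleophilic substitution by addition–elimination: the potassium alkoxide on Cc adds to C4 of the 4-methoxy-2-quinolone (a vinylogous carbamate; 6-endo attack; O on Cc and the Ca branch on Cb are already cis) and methoxide leaves, which closes pyran 1 with no change at any stereocentre.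

Compound list
1 | 2,3-dimethoxyaniline | COc1cccc(N)c1OC | starting material
2 | N-(methoxymethyl)-2,3-dimethoxyaniline | COCNc1cccc(OC)c1OC | intermediate
3 | 2,3-dimethoxy-N-methylaniline | CNc1cccc(OC)c1OC | intermediate
4 | diethyl malonate | CCOC(=O)CC(=O)OCC | starting material
5 | ethyl N-(2,3-dimethoxyphenyl)-N-methylmalonamate | CCOC(=O)CC(=O)N(C)c1cccc(OC)c1OC | intermediate
6 | 4-hydroxy-7,8-dimethoxy-1-methylquinolin-2(1H)-one | COc1ccc2c(O)cc(=O)n(C)c2c1OC | intermediate
7 | 4-hydroxy-3-iodo-7,8-dimethoxy-1-methylquinolin-2(1H)-one | COc1ccc2c(O)c(I)c(=O)n(C)c2c1OC | intermediate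
8 | 3-iodo-4,7,8-trimethoxy-1-methylquinolin-2(1H)-one | COc1ccc2c(OC)c(I)c(=O)n(C)c2c1OC | intermediate
9 | 3-iodo-7,8-dimethoxy-4-(methoxymethoxy)-1-methylquinolin-2(1H)-one | COCOc1c(I)c(=O)n(C)c2c(OC)c(OC)ccc12 | intermediate
10 | 2-methylprop-1-enylboronic acid | CC(C)=CB(O)O | starting material
11 | (+)-pinanediol, (1S,2S,3R,5S)-pinane-2,3-diol | C[C@@]1(O)[C@H](O)C[C@@H]2C[C@H]1C2(C)C | starting material
12 | (+)-pinanediol (2-methylprop-1-en-1-yl)boronate | CC(C)=CB1O[C@@H]2C[C@@H]3C[C@@H](C3(C)C)[C@]2(C)O1 | intermediate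
13 | dichloromethane | ClCCl | starting material
14 | dichloromethyllithium | [Li]C(Cl)Cl | intermediate
15 | (+)-pinanediol [(1S)-1-chloro-3-methylbut-2-en-1-yl]boronate | CC(C)=C[C@@H](Cl)B1O[C@@H]2C[C@@H]3C[C@@H](C3(C)C)[C@]2(C)O1 | intermediate
16 | 3-chloromagnesio-4,7,8-trimethoxy-1-methylquinolin-2(1H)-one | COc1ccc2c(OC)c([Mg]Cl)c(=O)n(C)c2c1OC | intermediate
17 | (+)-pinanediol [(1R)-1-ArA-3-methylbut-2-en-1-yl]boronate (Ca R) | COc1ccc2c(OC)c(c(=O)n(C)c2c1OC)[C@@H](C=C(C)C)B1O[C@@H]2C[C@@H]3C[C@@H](C3(C)C)[C@]2(C)O1 | intermediate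
18 | (+)-pinanediol [(1S,2R)-2-ArA-1-chloro-4-methylpent-3-en-1-yl]boronate | COc1ccc2c(OC)c(c(=O)n(C)c2c1OC)[C@@H](C=C(C)C)[C@@H](Cl)B1O[C@@H]2C[C@@H]3C[C@@H](C3(C)C)[C@]2(C)O1 | intermediate
19 | (+)-pinanediol [(3R,4R)-4-ArA-2,6-dimethylhepta-1,5-dien-3-yl]boronate (Cb R, Ca R) | COc1ccc2c(OC)c(c(=O)n(C)c2c1OC)[C@@H](C=C(C)C)[C@H](C(C)=C)B1O[C@@H]2C[C@@H]3C[C@@H](C3(C)C)[C@]2(C)O1 | intermediate
20 | (+)-pinanediol [(1S,2R,3S)-3-ArA-1-chloro-5-methyl-2-(prop-1-en-2-yl)hex-4-en-1-yl]boronate | COc1ccc2c(OC)c(c(=O)n(C)c2c1OC)[C@@H](C=C(C)C)[C@H](C(C)=C)[C@@H](Cl)B1O[C@@H]2C[C@@H]3C[C@@H](C3(C)C)[C@]2(C)O1 | intermediate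
21 | 3-chloromagnesio-7,8-dimethoxy-4-(methoxymethoxy)-1-methylquinolin-2(1H)-one | COCOc1c([Mg]Cl)c(=O)n(C)c2c(OC)c(OC)ccc12 | intermediate
22 | (+)-pinanediol [(1R,2R,3S)-3-ArA-1-ArB-5-methyl-2-(prop-1-en-2-yl)hex-4-en-1-yl]boronate (Cc R, Cb R, Ca S) | COc1ccc2c(OC)c(c(=O)n(C)c2c1OC)[C@@H](C=C(C)C)[C@H](C(C)=C)[C@@H](B1O[C@@H]2C[C@@H]3C[C@@H](C3(C)C)[C@]2(C)O1)c1c(OCOC)c2ccc(OC)c(OC)c2n(C)c1=O | intermediate
23 | 4-hydroxy analogue of 22 (MOM group removed from quinolone B) | COc1ccc2c(OC)c(c(=O)n(C)c2c1OC)[C@@H](C=C(C)C)[C@H](C(C)=C)[C@@H](B1O[C@@H]2C[C@@H]3C[C@@H](C3(C)C)[C@]2(C)O1)c1c(O)c2ccc(OC)c(OC)c2n(C)c1=O | intermediate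
24 | (+)-pinanediol {(3R,4R)-3-[(1S)-1-ArA-3-methylbut-2-en-1-yl]-7,8-dimethoxy-2,2,6-trimethyl-5-oxo-3,4,5,6-tetrahydro-2H-pyrano[3,2-c]quinolin-4-yl}boronate | COc1ccc2c(OC)c(c(=O)n(C)c2c1OC)[C@@H](C=C(C)C)[C@H]1[C@@H](B2O[C@@H]3C[C@@H]4C[C@@H](C4(C)C)[C@]3(C)O2)c2c(c3ccc(OC)c(OC)c3n(C)c2=O)OC1(C)C | intermediate
25 | (3S,4R)-3-[(1S)-1-ArA-3-methylbut-2-en-1-yl]-4-hydroxy-7,8-dimethoxy-2,2,6-trimethyl-3,4-dihydro-2H-pyrano[3,2-c]quinolin-5(6H)-one | COc1ccc2c(OC)c(c(=O)n(C)c2c1OC)[C@@H](C=C(C)C)[C@H]1[C@@H](O)c2c(c3ccc(OC)c(OC)c3n(C)c2=O)OC1(C)C | intermediate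
26 | CNP0314650.1, cis-fused bis(pyranoquinolinone) with Ca S, Cb S, Cc R | COc1ccc2c3c(c(=O)n(C)c2c1OC)[C@@H](C=C(C)C)[C@H]1[C@@H](O3)c2c(c3ccc(OC)c(OC)c3n(C)c2=O)OC1(C)C | target

Total step count: 13 (step 7, the preparation of the carbenoid solution, is run afresh before each of steps 8, 9 and 10).
Longest linear sequence: 10 steps (1 → 3 → 6 → 7 → 8 → 17 → 19 → 22 → 24 → 25 → 26; steps 1, 2, 3, 4, 8, 9, 10, 11, 12, 13).

Steps most likely to fail

Step 10. What may go wrong: the borate may form slowly at the crowded boron of 20, and loss of HCl across Cb–Cc may then compete with the aryl shift. Fallback, from 20 to 26: the sequence is stopped after the ZnCl2 stage and 20 is isolated. Buffered NaBO3 (THF/H2O, 0 °C) should oxidise its CHCl–B carbon to the aldehyde (2R,3S)-3-ArA-5-methyl-2-(prop-1-en-2-yl)hex-4-enal F1, used at once. Grignard 21 (from 9 and iPrMgCl·LiCl) is added to F1 at −78 °C, so that Cc–C3 is made by carbonyl addition; this should give the carbinol with Cc R F2 beside its Cc epimer F3. The facial selectivity cannot be predicted with confidence, so the two are to be separated by chromatography. KN(SiMe3)2/18-crown-6 in THF should close pyran 1 of F2 by displacement of methoxide, giving the MOM-protected pyran-1 compound F4. TsOH·H2O in CH2Cl2 then removes the MOM group (free 4-hydroxyquinolone F5) and closes pyran 2, arriving at 26.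

Step 13. What may go wrong: addition of the alkoxide to C4 may be too slow, because methoxide is a poor nucleofuge and the 7-methoxy group lowers the electrophilicity of C4, so that base-induced decomposition takes over. Fallback, from 25 to 26: LiCl in DMF at 130 °C should cleave only the vinylogous methyl ester of quinolone A, since chloride attacks the methyl carbon while aryl methyl ethers and the tertiary pyran ether do not react; this gives the 4-hydroxyquinolone F6. TsCl/Et3N in CH2Cl2 sulfonylates the acidic 4-OH in preference to the hindered secondary alcohol, giving the 4-tosylate F7. Cs2CO3 in DMF then lets the Cc alkoxide displace tosylate at C4, the standard substitution of 4-sulfonyloxy-2-quinolones, arriving at 26.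

Step 11. What may go wrong: the trisubstituted alkene may be protonated in competition, the cation may be captured by the amide oxygen instead of the 4-OH (linear 4-quinolone isomer), or a hydride shift from Cb may place a cation next to the C–B bond and lead to loss of boron. Fallback, from 22 to 24: HCl in MeOH at 0 °C removes only the MOM group and 23 is isolated. Hg(OCOCF3)2 in THF should then add to the less hindered 1,1-disubstituted alkene with ring closure by the 4-OH (alkoxymercuration, no free cation), giving the organomercurial F8. NaBH4/NaOH replaces mercury by hydrogen, arriving at 24.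

Further compounds
F1 | step 10 | (2R,3S)-3-ArA-5-methyl-2-(prop-1-en-2-yl)hex-4-enal | COc1ccc2c(OC)c(c(=O)n(C)c2c1OC)[C@@H](C=C(C)C)[C@H](C(C)=C)C=O
F2 | step 10 | (1R,2R,3S)-3-ArA-1-ArB-5-methyl-2-(prop-1-en-2-yl)hex-4-en-1-ol | COc1ccc2c(OC)c(c(=O)n(C)c2c1OC)[C@@H](C=C(C)C)[C@H](C(C)=C)[C@@H](O)c1c(OCOC)c2ccc(OC)c(OC)c2n(C)c1=O
F3 | step 10 | (1S,2R,3S)-3-ArA-1-ArB-5-methyl-2-(prop-1-en-2-yl)hex-4-en-1-ol (Cc epimer of F2) | COc1ccc2c(OC)c(c(=O)n(C)c2c1OC)[C@@H](C=C(C)C)[C@H](C(C)=C)[C@H](O)c1c(OCOC)c2ccc(OC)c(OC)c2n(C)c1=O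
F4 | step 10 | pyran-1 compound with ArB on Cc and isopropenyl on Cb (MOM ether; Ca S, Cb R, Cc R) | COc1ccc2c3c(c(=O)n(C)c2c1OC)[C@@H](C=C(C)C)[C@H](C(C)=C)[C@@H](O3)c1c(OCOC)c2ccc(OC)c(OC)c2n(C)c1=O
F5 | step 10 | 4-hydroxy analogue of F4 (MOM group removed) | COc1ccc2c3c(c(=O)n(C)c2c1OC)[C@@H](C=C(C)C)[C@H](C(C)=C)[C@@H](O3)c1c(O)c2ccc(OC)c(OC)c2n(C)c1=O
F6 | step 13 | 4-O-demethyl analogue of 25 (free 4-OH on quinolone A) | COc1ccc2c(O)c(c(=O)n(C)c2c1OC)[C@@H](C=C(C)C)[C@H]1[C@@H](O)c2c(c3ccc(OC)c(OC)c3n(C)c2=O)OC1(C)C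
F7 | step 13 | 4-tosylate of F6 (tosyloxy group on C4 of quinolone A) | COc1ccc2c(OS(=O)(=O)c3ccc(C)cc3)c(c(=O)n(C)c2c1OC)[C@@H](C=C(C)C)[C@H]1[C@@H](O)c2c(c3ccc(OC)c(OC)c3n(C)c2=O)OC1(C)C
F8 | step 11 | analogue of 24 with CH2HgOCOCF3 in place of one methyl of the CMe2 group (mixture at that carbon) | COc1ccc2c(OC)c(c(=O)n(C)c2c1OC)[C@@H](C=C(C)C)[C@H]1[C@@H](B2O[C@@H]3C[C@@H]4C[C@@H](C4(C)C)[C@]3(C)O2)c2c(c3ccc(OC)c(OC)c3n(C)c2=O)OC1(C)C[Hg]OC(=O)C(F)(F)F
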